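Lanaroflavone is disconnected at the O1–C8a bond of ring C in unit 1, the flavone whose C4' oxygen is the ether bridge to C8 of unit 2. In ring A of unit 1, C5, C7 and C8a all sit ortho or para to C4a, the carbon that carries the C4 carbonyl, so all three oxygens can start as C–F bonds of one symmetric 2,4,6-trifluorobenzoyl group. The precursor is a 1,3-diketone flanked by that ring and by a 4-aryloxyphenyl group that already carries methylated unit 2. One base-mediated intramolecular SNAr closes the pyranone and leaves two activated fluorides, which are later exchanged for methoxide before global demethylation.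

Key step: step 6

Remark: diketone 9 is drawn in its diketo form but should exist mainly as the chelated enol, which changes no step.

Step 1
Reactants: 1 apigenin
Product: 2 5,7-dimethoxy-2-(4-methoxyphenyl)chromen-4-one (apigenin trimethyl ether)
Conditions: Me2SO4 (6 equiv), K2CO3 (8 equiv), acetone, reflux, 48 h
Reagents that add atoms: dimethyl sulfate, COS(=O)(=O)OC
Why: Williamson O-methylation of all three phenols should go to completion with excess reagent and prolonged reflux, the chelated C5 hydroxyl being the last to react.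

Step 2
Reactants: 2 5,7-dimethoxy-2-(4-methoxyphenyl)chromen-4-one
Product: 3 8-iodo-5,7-dimethoxy-2-(4-methoxyphenyl)chromen-4-one
Conditions: NIS (1.05 equiv), CF3CO2H (cat.), MeCN, rt
Reagents that add atoms: N-iodosuccinimide, O=C1CCC(=O)N1I
Why: Electrophilic aromatic iodination should take place on the phloroglucinol-type ring A and at C8 rather than C6, because C6 is screened by two flanking methoxy groups (the C5 one turned toward it by the peri carbonyl) and C8 is the position that reacts in fully alkylated 5,7-dioxygenated flavones.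

Step 3
Reactants: 3 8-iodo-5,7-dimethoxy-2-(4-methoxyphenyl)chromen-4-one
Product: 5 8-hydroxy-5,7-dimethoxy-2-(4-methoxyphenyl)chromen-4-one, via pinacol boronate 4 (not isolated)
Conditions: B2pin2 (1.5 equiv), PdCl2(dppf) (5 mol %), KOAc (3 equiv), dioxane, 90 °C; then 30% aq H2O2, aq NaOH, THF, 0 °C → rt; Na2S2O3 quench, acidify to pH 5
Reagents that add atoms: hydrogen peroxide, OO (the C8 oxygen of 5); bis(pinacolato)diboron, CC1(C)OB(OC1(C)C)B1OC(C)(C)C(C)(C)O1 (the boryl group of intermediate 4 only)
Why: Miyaura borylation of the aryl iodide followed in the same flask by oxidative hydroxydeboronation (hydroperoxide adds to boron and the aryl group migrates to oxygen) should replace iodine by hydroxyl at C8 without touching the methyl ethers or the pyranone.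

Step 4
Reactants: 5 8-hydroxy-5,7-dimethoxy-2-(4-methoxyphenyl)chromen-4-one; 6 4-fluoroacetophenone
Product: 7 8-(4-acetylphenoxy)-5,7-dimethoxy-2-(4-methoxyphenyl)chromen-4-one
Conditions: K2CO3 (2 equiv), 6 (1.5 equiv), DMSO, 120 °C
Reagents that add atoms: none
Why: The C8 phenoxide, the only free hydroxyl in 5, should displace the fluoride para to the acetyl group in an intermolecular SNAr (addition–elimination) diaryl ether synthesis.

Step 5
Reactants: 7 8-(4-acetylphenoxy)-5,7-dimethoxy-2-(4-methoxyphenyl)chromen-4-one; 8 2,4,6-trifluorobenzoyl chloride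
Product: 9 1-[4-[[5,7-dimethoxy-2-(4-methoxyphenyl)-4-oxochromen-8-yl]oxy]phenyl]-3-(2,4,6-trifluorophenyl)propane-1,3-dione
Conditions: LiN(SiMe3)2 (2.2 equiv), THF, −78 °C; then 8 (1.05 equiv), −78 → 0 °C; aq NH4Cl
Reagents that add atoms: none
Why: Crossed Claisen-type C-acylation of the lithium enolate of the methyl ketone by the acid chloride should give the 1,3-diketone, the second equivalent of base holding the more acidic product as its chelated lithium enolate so that over-acylation is suppressed, while the hindered amide base neither adds to nor metalates the pyranone.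

Step 6
Reactants: 9 1-[4-[[5,7-dimethoxy-2-(4-methoxyphenyl)-4-oxochromen-8-yl]oxy]phenyl]-3-(2,4,6-trifluorophenyl)propane-1,3-dione
Product: 10 2-[4-[[5,7-dimethoxy-2-(4-methoxyphenyl)-4-oxochromen-8-yl]oxy]phenyl]-5,7-difluorochromen-4-one
Conditions: K2CO3 (2 equiv), dry DMF (0.05 M), 60 °C
Reagents that add atoms: none
Why: Carbonate deprotonates the acidic 1,3-diketone, and the enolate oxygen on the aryloxyphenyl side adds to one ortho C–F carbon of the trifluorophenyl ring to give a Meisenheimer anion delocalised into the neighbouring carbonyl; loss of fluoride then restores aromaticity and forms the O1–C8a bond. The closest known reaction type is the base-induced intramolecular SNAr cyclisation of 1-(2-fluoroaryl)-1,3-diketones to flavones. Ring C of unit 1 closes as a six-membered ring in a 6-endo-trig fashion, the attacked arene carbon C8a acting as the β-carbon of the aryl ketone in an oxa-Michael-like addition–elimination. No stereocentre is formed. The step needs attack through oxygen and a single regiochemistry: the enolate carbon could reach the ring only through a four-membered transition state, the two ortho fluorides are equivalent by symmetry, and the para fluoride is out of intramolecular reach, intermolecular attack on it being held back by dilution. The fluorides left at C5 and C7 are not displaced by carbonate and are kept for the next step.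

Step 7
Reactants: 10 2-[4-[[5,7-dimethoxy-2-(4-methoxyphenyl)-4-oxochromen-8-yl]oxy]phenyl]-5,7-difluorochromen-4-one
Product: 11 2-[4-[[5,7-dimethoxy-2-(4-methoxyphenyl)-4-oxochromen-8-yl]oxy]phenyl]-5,7-dimethoxychromen-4-one (lanaroflavone pentamethyl ether)
Conditions: NaOMe (6 equiv), MeOH–THF 1:1, reflux; dilute HCl work-up
Reagents that add atoms: sodium methoxide, [Na+].[O-]C
Why: Twofold SNAr by methoxide at C5 and C7 of unit 1, ortho and para to the acyl-bearing C4a, should exchange both fluorides, whereas the C4' aryloxy group is a much poorer leaving group on a ring activated only through the C2=C3 link, and any reversible methoxide addition at C2 of a pyranone re-closes on acidic work-up.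

Step 8
Reactants: 11 2-[4-[[5,7-dimethoxy-2-(4-methoxyphenyl)-4-oxochromen-8-yl]oxy]phenyl]-5,7-dimethoxychromen-4-one
Product: 12 lanaroflavone, 2-[4-[[5,7-dihydroxy-2-(4-hydroxyphenyl)-4-oxochromen-8-yl]oxy]phenyl]-5,7-dihydroxychromen-4-one
Conditions: BBr3 (15 equiv), CH2Cl2, −78 °C → rt; then MeOH, H2O
Reagents that add atoms: none
Why: Lewis-acid ether cleavage with BBr3 (bromide attacks the methyl carbon of each boron-complexed aryl methyl ether in an SN2 sense) should remove all five methyl groups, while the diaryl ether offers no sp3 carbon and stays intact and the aprotic low-temperature conditions avoid the Wessely–Moser-type ring-opening isomerisation of the 8-aryloxy-5,7-dihydroxy unit that hot protic acids could cause.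

Compound list
1 | apigenin, 5,7-dihydroxy-2-(4-hydroxyphenyl)chromen-4-one | O=c1cc(-c2ccc(O)cc2)oc2cc(O)cc(O)c12 | starting material
2 | 5,7-dimethoxy-2-(4-methoxyphenyl)chromen-4-one | COc1ccc(cc1)-c1cc(=O)c2c(OC)cc(OC)cc2o1 | intermediate
3 | 8-iodo-5,7-dimethoxy-2-(4-methoxyphenyl)chromen-4-one | COc1ccc(cc1)-c1cc(=O)c2c(OC)cc(OC)c(I)c2o1 | intermediate
4 | 5,7-dimethoxy-2-(4-methoxyphenyl)-8-(4,4,5,5-tetramethyl-1,3,2-dioxaborolan-2-yl)chromen-4-one | COc1ccc(cc1)-c1cc(=O)c2c(OC)cc(OC)c(B3OC(C)(C)C(C)(C)O3)c2o1 | intermediate
5 | 8-hydroxy-5,7-dimethoxy-2-(4-methoxyphenyl)chromen-4-one | COc1ccc(cc1)-c1cc(=O)c2c(OC)cc(OC)c(O)c2o1 | intermediate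
6 | 4-fluoroacetophenone | CC(=O)c1ccc(F)cc1 | starting material
7 | 8-(4-acetylphenoxy)-5,7-dimethoxy-2-(4-methoxyphenyl)chromen-4-one | CC(=O)c1ccc(cc1)Oc1c(OC)cc(OC)c2c1oc(cc2=O)-c1ccc(OC)cc1 | intermediate
8 | 2,4,6-trifluorobenzoyl chloride | O=C(Cl)c1c(F)cc(F)cc1F | starting material
9 | 1-[4-[[5,7-dimethoxy-2-(4-methoxyphenyl)-4-oxochromen-8-yl]oxy]phenyl]-3-(2,4,6-trifluorophenyl)propane-1,3-dione | O=C(CC(=O)c1c(F)cc(F)cc1F)c1ccc(cc1)Oc1c(OC)cc(OC)c2c1oc(cc2=O)-c1ccc(OC)cc1 | intermediate
10 | 2-[4-[[5,7-dimethoxy-2-(4-methoxyphenyl)-4-oxochromen-8-yl]oxy]phenyl]-5,7-difluorochromen-4-one | Fc1cc(F)c2c(c1)oc(cc2=O)-c1ccc(cc1)Oc1c(OC)cc(OC)c2c1oc(cc2=O)-c1ccc(OC)cc1 | intermediate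
11 | 2-[4-[[5,7-dimethoxy-2-(4-methoxyphenyl)-4-oxochromen-8-yl]oxy]phenyl]-5,7-dimethoxychromen-4-one | COc1cc(OC)c2c(c1)oc(cc2=O)-c1ccc(cc1)Oc1c(OC)cc(OC)c2c1oc(cc2=O)-c1ccc(OC)cc1 | intermediate
12 | lanaroflavone | O=c1cc(-c2ccc(Oc3c(O)cc(O)c4c(=O)cc(-c5ccc(O)cc5)oc34)cc2)oc2cc(O)cc(O)c12 | target

Total step count: 8. Longest linear sequence: 8 steps (1 to 12).

Steps most likely to fail

Step 7 (exchange of both fluorides). The second substitution may stall once the first methoxy group has lowered the electrophilicity of ring A. Forcing it may let methoxide cleave the diaryl ether by attack at C4' of unit 1, or degrade a pyranone by ring opening. The fallback sets out from 5 and comes back at 11. It brings in ring A of unit 1 with its oxygens already in place and closes ring C by chalcone oxidative cyclisation instead of fluoride displacement. Phenol 5 is arylated with 4-fluorobenzaldehyde (K2CO3, DMF, 100 °C) to give 4-[[5,7-dimethoxy-2-(4-methoxyphenyl)-4-oxochromen-8-yl]oxy]benzaldehyde F1. Claisen–Schmidt condensation of this aldehyde with commercial 2-hydroxy-4,6-dimethoxyacetophenone (KOH, EtOH, rt) should give (E)-3-[4-[[5,7-dimethoxy-2-(4-methoxyphenyl)-4-oxochromen-8-yl]oxy]phenyl]-1-(2-hydroxy-4,6-dimethoxyphenyl)prop-2-en-1-one F2. I2 (cat.) in DMSO at 120 °C then cyclises and dehydrogenates the 2'-hydroxychalcone to 11.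

Step 5 (C-acylation of the methyl ketone). Acylation may go to the enolate oxygen or occur twice, and the enolate or the amide base may attack an activated C–F bond of the acid chloride. The fallback sets out from 7 and comes back at 9. It replaces acylation by aldol addition and oxidation. The lithium enolate of 7 (LiN(SiMe3)2, 1.1 equiv, THF, −78 °C) is added to 2,4,6-trifluorobenzaldehyde to give racemic 1-[4-[[5,7-dimethoxy-2-(4-methoxyphenyl)-4-oxochromen-8-yl]oxy]phenyl]-3-hydroxy-3-(2,4,6-trifluorophenyl)propan-1-one F3. Dess–Martin periodinane (CH2Cl2, rt) should oxidise this β-hydroxy ketone to 9.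

Step 3 (borylation and oxidation at C8). The hindered iodide, flanked by two ortho oxygens, may undergo reductive loss of iodine faster than borylation, and the electron-rich phenol may be over-oxidised by peroxide. The fallback sets out from 3 and comes back at 7. It reverses the polarity of the ether formation: Ullmann-type C–O coupling of iodide 3 with 4-hydroxyacetophenone (CuI, picolinic acid, K3PO4, DMSO, 90 °C) should give 7 directly, replacing steps 3 and 4. No compound outside the list is formed (F0).

Further compounds
F1 | step 7 | 4-[[5,7-dimethoxy-2-(4-methoxyphenyl)-4-oxochromen-8-yl]oxy]benzaldehyde | O=Cc1ccc(cc1)Oc1c(OC)cc(OC)c2c1oc(cc2=O)-c1ccc(OC)cc1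
F2 | step 7 | (E)-3-[4-[[5,7-dimethoxy-2-(4-methoxyphenyl)-4-oxochromen-8-yl]oxy]phenyl]-1-(2-hydroxy-4,6-dimethoxyphenyl)prop-2-en-1-one | COc1cc(OC)c(c(O)c1)C(=O)/C=C/c1ccc(cc1)Oc1c(OC)cc(OC)c2c1oc(cc2=O)-c1ccc(OC)cc1
F3 | step 5 | 1-[4-[[5,7-dimethoxy-2-(4-methoxyphenyl)-4-oxochromen-8-yl]oxy]phenyl]-3-hydroxy-3-(2,4,6-trifluorophenyl)propan-1-one (racemic) | O=C(CC(O)c1c(F)cc(F)cc1F)c1ccc(cc1)Oc1c(OC)cc(OC)c2c1oc(cc2=O)-c1ccc(OC)cc1
F0 | step 3 | none | none
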